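## Retrosynthetic overview

1. Isoamoritin ⇐ threefold MOM cleavage of the (2S)-tris-MOM flavanone. Rings A and B are bought as benzenes. Ring C is the only ring made, and it is closed in the penultimate step.
2. Ring C ⇐ a one-operation formal [4+2] annulation that makes O1–C8a and C4–C4a. The partners are 3,5-bis(MOMO)-4,6-diprenylbenzyne (C4a≡C8a, from an ortho-silylaryl triflate) and the O1–C2–C3–C4 chain of an (S)-3-aryl-3-silyloxy Weinreb propanamide. The alkoxide adds to the aryne and the resulting aryl anion is acylated.
3. Enabling feature: ring A is hexasubstituted, its C5 oxygen stands next to C4a, and C8a stands next to the C8 prenyl carbon. The C5–O dipole polarises the C4a≡C8a aryne, so O1 enters at C8a and the carbanion arises at C4a, from which C4 is reached by a six-membered closure. The C2–O1 bond already exists, so C2 is never touched.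
4. Aryne precursor ⇐ phloroglucinol, whose third oxygen becomes the triflate leaving group, by MOM- and carbamate-directed ortho-metalations (prenyl, SiMe3, prenyl).
5. Chain ⇐ 3-bromo-4,5-dihydroxybenzaldehyde by selective O-methylation, Stille prenylation, acetate aldol/oxidation and asymmetric transfer hydrogenation, which sets C2.

Key step: step 15

Assumption: the (2S) configuration encoded in the SMILES is the goal. Flavanone numbering is used (O1, C2–C4, C4a, C5–C8, C8a; primes for ring B). Prenyl = 3-methylbut-2-en-1-yl and MOM = CH2OCH3. Tributyl(prenyl)stannane, LDA and the Ru catalyst are bought.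

## Route

Step 1
Reactants: 1 phloroglucinol
Product: 2 3,5-bis(methoxymethoxy)phenol
Conditions: MOMCl (2.0 equiv), iPr2NEt (2.2 equiv), DMF, 0 °C → rt; chromatography
Reagents that add atoms: chloromethyl methyl ether (MOMCl), COCCl
Why: Williamson-type O-alkylation of three equivalent phenols, limited by stoichiometry to the bis-acetal (separable from the mono- and tris-ethers), leaves exactly one free OH, the oxygen that later leaves as triflate.

Step 2
Reactants: 2 3,5-bis(methoxymethoxy)phenol
Product: 4 3,5-bis(methoxymethoxy)-4-prenylphenol, via dilithio species 3 (not isolated)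
Conditions: n-BuLi (2.2 equiv), TMEDA, THF, 0 °C; prenyl bromide (1.0 equiv), −78 → 0 °C; AcOH quench
Reagents that add atoms: prenyl bromide, CC(C)=CCBr
Why: Directed ortho-metalation: after O-deprotonation the C–H between the two chelating OMOM groups is the most activated ring position, and the aryllithium carbon of 3 is far more nucleophilic than its lithium phenoxide oxygen, so one equivalent of the allylic bromide should be taken up by SN2 C-alkylation.

Step 3
Reactants: 4 3,5-bis(methoxymethoxy)-4-prenylphenol
Product: 5 3,5-bis(methoxymethoxy)-4-prenylphenyl N,N-diethylcarbamate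
Conditions: Et2NCOCl, K2CO3, MeCN, reflux
Reagents that add atoms: N,N-diethylcarbamoyl chloride, CCN(CC)C(=O)Cl
Why: O-Carbamoylation of the phenoxide (acyl substitution) installs the strongest oxygen-based directing group for the next two metalations and does not affect the prenyl and MOM groups.

Step 4
Reactants: 5 3,5-bis(methoxymethoxy)-4-prenylphenyl N,N-diethylcarbamate
Product: 7 3,5-bis(methoxymethoxy)-4-prenyl-2-(trimethylsilyl)phenyl N,N-diethylcarbamate, via aryllithium 6 (not isolated)
Conditions: s-BuLi, TMEDA, THF, −78 °C; TMSCl, −78 °C → rt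
Reagents that add atoms: chlorotrimethylsilane, C[Si](C)(C)Cl
Why: Directed ortho-metalation at a position flanked by the carbamate and an OMOM group (cooperative 1,3-directing effect, the two such positions being equivalent), followed by silylation at −78 °C, where the anionic ortho-Fries rearrangement is frozen.

Step 5
Reactants: 7 3,5-bis(methoxymethoxy)-4-prenyl-2-(trimethylsilyl)phenyl N,N-diethylcarbamate
Product: 9 3,5-bis(methoxymethoxy)-2,4-diprenyl-6-(trimethylsilyl)phenyl N,N-diethylcarbamate, via aryllithium 8 (not isolated)
Conditions: s-BuLi, TMEDA, THF, −78 °C; CuBr·SMe2 (10 mol %), prenyl bromide, −78 → −20 °C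
Reagents that add atoms: prenyl bromide, CC(C)=CCBr
Why: Directed ortho-metalation of the last ring C–H (again between carbamate and OMOM) and copper-catalysed SN2 allylation below the onset of the anionic ortho-Fries shift; no prenyl group stands next to the carbamate during the lithiation, which limits lateral deprotonation.

Step 6
Reactants: 9 3,5-bis(methoxymethoxy)-2,4-diprenyl-6-(trimethylsilyl)phenyl N,N-diethylcarbamate
Product: 10 3,5-bis(methoxymethoxy)-2,4-diprenyl-6-(trimethylsilyl)phenol
Conditions: LiAlH4, THF, 0 °C → reflux; H2O work-up (no acid)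
Reagents that add atoms: none
Why: Hydride reduction of the aryl carbamate (acyl substitution to the phenoxide, then reduction of the formamide) frees the hindered phenol under non-acidic conditions that spare the acid-labile aryl–Si bond, the acetals and the alkenes.

Step 7
Reactants: 10 3,5-bis(methoxymethoxy)-2,4-diprenyl-6-(trimethylsilyl)phenol
Product: 12 3,5-bis(methoxymethoxy)-2,4-diprenyl-6-(trimethylsilyl)phenyl trifluoromethanesulfonate, via lithium phenoxide 11 (not isolated)
Conditions: n-BuLi, Et2O, −78 °C; Tf2O, −78 → 0 °C
Reagents that add atoms: trifluoromethanesulfonic anhydride, O=S(=O)(OS(=O)(=O)C(F)(F)F)C(F)(F)F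
Why: O-Sulfonylation of the pre-formed lithium phenoxide with the small, very reactive anhydride is the standard last step to an ortho-silylaryl triflate (Kobayashi aryne precursor) and avoids acid.

Step 8
Reactants: 13 3-bromo-4,5-dihydroxybenzaldehyde
Product: 14 3-bromo-5-hydroxy-4-methoxybenzaldehyde
Conditions: MeI (1.05 equiv), Li2CO3, DMF, 40 °C
Reagents that add atoms: iodomethane, CI
Why: Chemoselective Williamson methylation: the 4-OH, para to the formyl group and ortho to bromine, is the more acidic phenol and the only one ionised by the weak base.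

Step 9
Reactants: 14 3-bromo-5-hydroxy-4-methoxybenzaldehyde
Product: 15 3-bromo-4-methoxy-5-(methoxymethoxy)benzaldehyde
Conditions: MOMCl, iPr2NEt, CH2Cl2, 0 °C → rt
Reagents that add atoms: chloromethyl methyl ether (MOMCl), COCCl
Why: MOM protection (O-alkylation) of the remaining phenol masks the only acidic and nucleophilic site of ring B for the organometallic steps and the aryne step.

Step 10
Reactants: 15 3-bromo-4-methoxy-5-(methoxymethoxy)benzaldehyde
Product: 16 4-methoxy-3-(methoxymethoxy)-5-prenylbenzaldehyde
Conditions: Bu3Sn(prenyl), Pd(PPh3)4 (5 mol %), DMF, 100 °C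
Reagents that add atoms: tributyl(3-methylbut-2-en-1-yl)stannane, CCCC[Sn](CCCC)(CCCC)CC=C(C)C
Why: Stille cross-coupling of the aryl bromide with the allylic stannane transfers the prenyl group through its unsubstituted terminus and tolerates the aldehyde.

Step 11
Reactants: 16 4-methoxy-3-(methoxymethoxy)-5-prenylbenzaldehyde; 17 N-methoxy-N-methylacetamide
Product: 19 rac-3-hydroxy-N-methoxy-3-[4-methoxy-3-(methoxymethoxy)-5-prenylphenyl]-N-methylpropanamide, via lithium enolate 18 (not isolated)
Conditions: LDA, THF, −78 °C; then 16, −78 °C; AcOH quench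
Reagents that add atoms: none
Why: Lithium enolate acetate aldol addition of the Weinreb acetamide to the non-enolisable aldehyde; the carbinol centre is formed racemic and is erased in the next step.

Step 12
Reactants: 19 racemic β-hydroxy Weinreb amide
Product: 20 N-methoxy-3-[4-methoxy-3-(methoxymethoxy)-5-prenylphenyl]-N-methyl-3-oxopropanamide
Conditions: Dess–Martin periodinane (1.1 equiv), CH2Cl2, 0 °C → rt
Reagents that add atoms: none
Why: Dess–Martin oxidation of the benzylic secondary alcohol under near-neutral conditions gives the β-keto amide without touching alkenes or acetals.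

Step 13
Reactants: 20 β-keto Weinreb amide
Product: 21 (S)-3-hydroxy-N-methoxy-3-[4-methoxy-3-(methoxymethoxy)-5-prenylphenyl]-N-methylpropanamide
Conditions: RuCl[(S,S)-TsDPEN](p-cymene) (1 mol %), HCO2H–Et3N (5:2), EtOAc, 30 °C
Reagents that add atoms: none
Why: Noyori–Ikariya asymmetric transfer hydrogenation: the (S,S)-TsDPEN–Ru hydride delivers H to the Re face of the aryl ketone through the CH/π-organised six-membered outer-sphere transition state, which sets the (S)-carbinol (the future C2) and leaves the isolated trisubstituted alkene untouched.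

Step 14
Reactants: 21 (S)-β-hydroxy Weinreb amide
Product: 22 (S)-N-methoxy-3-[4-methoxy-3-(methoxymethoxy)-5-prenylphenyl]-N-methyl-3-(trimethylsilyloxy)propanamide
Conditions: TMSCl, imidazole, CH2Cl2, 0 °C
Reagents that add atoms: chlorotrimethylsilane, C[Si](C)(C)Cl
Why: Silylation of the secondary alcohol removes the only proton that could quench the aryl anion of the key step and stores the alkoxide in a fluoride-releasable form, with no change at the stereocentre.

Step 15
Reactants: 12 ortho-silylaryl triflate; 22 (S)-β-silyloxy Weinreb amide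
Product: 27 (2S)-2-[4-methoxy-3-(methoxymethoxy)-5-prenylphenyl]-5,7-bis(methoxymethoxy)-6,8-diprenylchroman-4-one, via aryne 23 (not isolated), via potassium alkoxide 24 (not isolated), via C4a aryl anion 25 (not isolated), via tetrahedral adduct 26 (not isolated)
Conditions: THF solution of 12 (1.2 equiv) and 22 added over 2 h to spray-dried KF (4 equiv)/18-crown-6 (4 equiv), THF, −20 → 0 °C; then AcOH, THF, −20 °C
Reagents that add atoms: none
Why: Proposed new method: fluoride strips the C–SiMe3 group of 12 (1,2-elimination of triflate, Kobayashi aryne generation) and the O–SiMe3 group of 22, so that aryne 23 and alkoxide 24 meet at low stationary concentration, O1 adds to C8a, the resulting C4a carbanion 25 attacks the Weinreb carbonyl C4, and adduct 26 releases the ketone only on the acidic quench. The closest known reaction types are the fluoride-triggered annulation of arynes with salicylate esters to xanthones, the aryne insertion into the N–C(O) bond of β-lactams to dihydroquinolinones and the Parham cyclisation of aryllithiums onto Weinreb amides; what is new is an aliphatic aldol-type alkoxide as the first nucleophile. Ring C closes in a 6-exo-trig mode (in-plane sp2 carbanion onto the tethered C=O), which should outrun proton transfer because the medium is aprotic THF and amide α-protons are only weakly acidic. No lasting stereocentre is created: C2 comes from 22 with its C2–O1 bond untouched, hence retention, and the transient C4 hemiaminal centre vanishes on work-up. Regioselectivity is secured by the C5 OMOM oxygen, whose inductive pull distorts the aryne so that nucleophiles enter at the remote C8a and the charge develops at C4a next to it (both aryne carbons are flanked alike sterically); the anionic O-nucleophile should outcompete intermolecular ene reactions of the prenyl groups, and an intramolecular ene reaction of the C8 prenyl group is geometrically out of reach. The amide resists transacylation by 24 and slows retro-aldol cleavage, and storing C4 as 26 keeps base away from an enolisable flavanone, which blocks E1cB opening of ring C and racemisation.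

Step 16
Reactants: 27 (2S)-tris-MOM flavanone
Product: 28 isoamoritin, (2S)-5,7-dihydroxy-2-(3-hydroxy-4-methoxy-5-prenylphenyl)-6,8-diprenylchroman-4-one
Conditions: 3 M aq HCl, MeOH, 45 °C, short time; NaHCO3 work-up
Reagents that add atoms: none
Why: Acid-catalysed transacetalisation of the three aryl MOM ethers to dimethoxymethane is the usual end game for prenylated flavanones; C2 is not involved, and mild acid avoids the base-induced ring opening that racemises 5-hydroxyflavanones.

## Compound list

1 | phloroglucinol | Oc1cc(O)cc(O)c1 | starting material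
2 | 3,5-bis(methoxymethoxy)phenol | COCOc1cc(O)cc(OCOC)c1 | intermediate
3 | dilithio species of 2 (O-Li, C4-Li; not isolated) | [Li]Oc1cc(OCOC)c([Li])c(OCOC)c1 | intermediate
4 | 3,5-bis(methoxymethoxy)-4-prenylphenol | Oc1cc(OCOC)c(CC=C(C)C)c(OCOC)c1 | intermediate
5 | 3,5-bis(methoxymethoxy)-4-prenylphenyl N,N-diethylcarbamate | CCN(CC)C(=O)Oc1cc(OCOC)c(CC=C(C)C)c(OCOC)c1 | intermediate
6 | 2-lithio derivative of 5 (not isolated) | [Li]c1c(OCOC)c(CC=C(C)C)c(OCOC)cc1OC(=O)N(CC)CC | intermediate
7 | 3,5-bis(methoxymethoxy)-4-prenyl-2-(trimethylsilyl)phenyl N,N-diethylcarbamate | C[Si](C)(C)c1c(OCOC)c(CC=C(C)C)c(OCOC)cc1OC(=O)N(CC)CC | intermediate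
8 | 6-lithio derivative of 7 (not isolated) | C[Si](C)(C)c1c(OCOC)c(CC=C(C)C)c(OCOC)c([Li])c1OC(=O)N(CC)CC | intermediate
9 | 3,5-bis(methoxymethoxy)-2,4-diprenyl-6-(trimethylsilyl)phenyl N,N-diethylcarbamate | C[Si](C)(C)c1c(OCOC)c(CC=C(C)C)c(OCOC)c(CC=C(C)C)c1OC(=O)N(CC)CC | intermediate
10 | 3,5-bis(methoxymethoxy)-2,4-diprenyl-6-(trimethylsilyl)phenol | C[Si](C)(C)c1c(OCOC)c(CC=C(C)C)c(OCOC)c(CC=C(C)C)c1O | intermediate
11 | lithium phenoxide of 10 (not isolated) | C[Si](C)(C)c1c(OCOC)c(CC=C(C)C)c(OCOC)c(CC=C(C)C)c1O[Li] | intermediate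
12 | 3,5-bis(methoxymethoxy)-2,4-diprenyl-6-(trimethylsilyl)phenyl trifluoromethanesulfonate | C[Si](C)(C)c1c(OCOC)c(CC=C(C)C)c(OCOC)c(CC=C(C)C)c1OS(=O)(=O)C(F)(F)F | intermediate
13 | 3-bromo-4,5-dihydroxybenzaldehyde | O=Cc1cc(O)c(O)c(Br)c1 | starting material
14 | 3-bromo-5-hydroxy-4-methoxybenzaldehyde | COc1c(O)cc(C=O)cc1Br | intermediate
15 | 3-bromo-4-methoxy-5-(methoxymethoxy)benzaldehyde | COCOc1cc(C=O)cc(Br)c1OC | intermediate
16 | 4-methoxy-3-(methoxymethoxy)-5-prenylbenzaldehyde | COCOc1cc(C=O)cc(CC=C(C)C)c1OC | intermediate
17 | N-methoxy-N-methylacetamide | CC(=O)N(C)OC | starting material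
18 | lithium enolate of 17 (not isolated) | C=C(O[Li])N(C)OC | intermediate
19 | rac-3-hydroxy-N-methoxy-3-[4-methoxy-3-(methoxymethoxy)-5-prenylphenyl]-N-methylpropanamide | COc1c(OCOC)cc(C(O)CC(=O)N(C)OC)cc1CC=C(C)C | intermediate
20 | N-methoxy-3-[4-methoxy-3-(methoxymethoxy)-5-prenylphenyl]-N-methyl-3-oxopropanamide | COc1c(OCOC)cc(C(=O)CC(=O)N(C)OC)cc1CC=C(C)C | intermediate
21 | (S)-3-hydroxy-N-methoxy-3-[4-methoxy-3-(methoxymethoxy)-5-prenylphenyl]-N-methylpropanamide | COc1c(OCOC)cc([C@H](CC(=O)N(C)OC)O)cc1CC=C(C)C | intermediate
22 | (S)-N-methoxy-3-[4-methoxy-3-(methoxymethoxy)-5-prenylphenyl]-N-methyl-3-(trimethylsilyloxy)propanamide | COc1c(OCOC)cc([C@H](CC(=O)N(C)OC)O[Si](C)(C)C)cc1CC=C(C)C | intermediate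
23 | 3,5-bis(methoxymethoxy)-4,6-diprenylbenzyne (not isolated) | C1#CC(OCOC)=C(CC=C(C)C)C(OCOC)=C1CC=C(C)C | intermediate
24 | potassium (S)-alkoxide of 21 (not isolated) | COc1c(OCOC)cc([C@H](CC(=O)N(C)OC)[O-])cc1CC=C(C)C.[K+] | intermediate
25 | (S)-aryl ether carrying the C4a carbanion, potassium salt (not isolated) | COc1c(OCOC)cc([C@H](CC(=O)N(C)OC)Oc2c(CC=C(C)C)c(OCOC)c(CC=C(C)C)c(OCOC)[c-]2)cc1CC=C(C)C.[K+] | intermediate
26 | (2S)-4-[methoxy(methyl)amino]chroman-4-olate, potassium salt, C4 undefined (not isolated) | COc1c(OCOC)cc([C@@H]2CC([O-])(N(C)OC)c3c(OCOC)c(CC=C(C)C)c(OCOC)c(CC=C(C)C)c3O2)cc1CC=C(C)C.[K+] | intermediate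
27 | (2S)-2-[4-methoxy-3-(methoxymethoxy)-5-prenylphenyl]-5,7-bis(methoxymethoxy)-6,8-diprenylchroman-4-one | COc1c(OCOC)cc([C@@H]2CC(=O)c3c(OCOC)c(CC=C(C)C)c(OCOC)c(CC=C(C)C)c3O2)cc1CC=C(C)C | intermediate
28 | isoamoritin | COc1c(O)cc([C@@H]2CC(=O)c3c(O)c(CC=C(C)C)c(O)c(CC=C(C)C)c3O2)cc1CC=C(C)C | target

## Step count and risks

Total step count: 16 (steps 1–7 for ring A, steps 8–14 for the ring B chain, steps 15–16 joint).
Longest linear sequence: 9 steps (13 → 28 through steps 8–16; the branch from 1 is equally long).

Steps most likely to fail: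

**Step 15 (Proposed new method).**
- Possible failures:
  - The C4a carbanion may be protonated before it captures the amide.
  - O-arylation by the hindered secondary alkoxide may be slower than consumption of the aryne by ene-type pathways.
  - The alkoxide may undergo retro-aldol cleavage.
  - The tetrahedral adduct may collapse before the quench, followed by base-induced opening of ring C and loss of configuration.
- The fallback sets out from aldehyde 16 and triflate 12 and comes back at 27.
- Knoevenagel–Doebner condensation of 16 with malonic acid (pyridine, piperidine, 90 °C) should give (E)-3-[4-methoxy-3-(methoxymethoxy)-5-prenylphenyl]acrylic acid F1.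
- CsF in hot THF with 12 then effects the known intermolecular C–O insertion of an aryne into a carboxylic acid (carboxylate oxygen to C8a, acyl shift to C4a). This gives 2'-hydroxy-4',6'-bis(methoxymethoxy)-3',5'-diprenyl chalcone F2.
- NaOAc in EtOH closes ring C by oxa-Michael addition to the racemic tris-MOM flavanone F3.
- Preparative HPLC on a chiral stationary phase delivers 27.

**Step 16.**
- Possible failures:
  - Acid-induced cyclisation of the prenyl groups onto the freshly liberated ortho phenols (chroman formation).
  - Partial loss of configuration through reversible opening of ring C during prolonged acid exposure.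
- The fallback sets out from 27 and comes back at 28 and uses no Brønsted acid.
- TMSOTf and 2,2'-bipyridyl (CH2Cl2, 0 °C) exchange the three aryl MOM ethers for silyl ethers, giving (2S)-tris(trimethylsilyl) ether of isoamoritin F4.
- F4 is hydrolysed by water at neutral pH to 28.

**Step 2.**
- Possible failures:
  - Sluggish ring lithiation of the aggregated lithium phenoxide.
  - Competing O-alkylation, or lithiation next to the phenoxide oxygen.
- The fallback sets out from 2 and comes back at 4.
- TIPSCl and imidazole (DMF) give [3,5-bis(methoxymethoxy)phenoxy]triisopropylsilane F5. Its bulky, non-directing silyl ether leaves only the position between the OMOM groups open.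
- n-BuLi (THF, 0 °C) and prenyl bromide give [3,5-bis(methoxymethoxy)-4-prenylphenoxy]triisopropylsilane F6.
- TBAF (THF, 0 °C) returns 4.

Further compounds
F1 | step 15 | (E)-3-[4-methoxy-3-(methoxymethoxy)-5-prenylphenyl]acrylic acid | COc1c(OCOC)cc(/C=C/C(=O)O)cc1CC=C(C)C
F2 | step 15 | (E)-1-[2-hydroxy-4,6-bis(methoxymethoxy)-3,5-diprenylphenyl]-3-[4-methoxy-3-(methoxymethoxy)-5-prenylphenyl]prop-2-en-1-one | COc1c(OCOC)cc(/C=C/C(=O)c2c(O)c(CC=C(C)C)c(OCOC)c(CC=C(C)C)c2OCOC)cc1CC=C(C)C
F3 | step 15 | rac-2-[4-methoxy-3-(methoxymethoxy)-5-prenylphenyl]-5,7-bis(methoxymethoxy)-6,8-diprenylchroman-4-one | COc1c(OCOC)cc(C2CC(=O)c3c(OCOC)c(CC=C(C)C)c(OCOC)c(CC=C(C)C)c3O2)cc1CC=C(C)C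
F4 | step 16 | (2S)-2-[4-methoxy-5-prenyl-3-(trimethylsilyloxy)phenyl]-6,8-diprenyl-5,7-bis(trimethylsilyloxy)chroman-4-one | COc1c(O[Si](C)(C)C)cc([C@@H]2CC(=O)c3c(O[Si](C)(C)C)c(CC=C(C)C)c(O[Si](C)(C)C)c(CC=C(C)C)c3O2)cc1CC=C(C)C
F5 | step 2 | [3,5-bis(methoxymethoxy)phenoxy]triisopropylsilane | COCOc1cc(O[Si](C(C)C)(C(C)C)C(C)C)cc(OCOC)c1
F6 | step 2 | [3,5-bis(methoxymethoxy)-4-prenylphenoxy]triisopropylsilane | COCOc1cc(O[Si](C(C)C)(C(C)C)C(C)C)cc(OCOC)c1CC=C(C)C
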